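**Retrosynthetic overview**

- Feature: the only ring is a cyclohexane, C1–C6. Its CH carbon C2 (3-oxobutyl arm) lies between the quaternary C1 (CH3, acyl) and the gem-dimethyl carbon C3. C3 can carry a tertiary positive charge and is the direct neighbour of C2, so C2–C3 is the ring-closing bond, made after C1 so that C1 dictates C2.
- Late disconnections: the acetate comes from the allylic alcohol and the arm methyl ketone from a but-3-enyl group (Wacker). The C1 ketone comes from a C1 aldehyde plus a C5 homoallyllithium (from but-3-yn-1-ol), followed by oxidation.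
- The butenyl arm grows from a C2 vinyl group by hydroboration and B-alkyl Suzuki coupling with vinyl bromide.
- Ring formation (one ring, step 7): a C3 cation is captured by the γ-carbon of an (E)-allylsilane, giving C2–C3 and the C2 vinyl group.
- The acyclic precursor comes from geraniol by asymmetric epoxidation, silylation, a 1,2-shift to the quaternary aldehyde (sets C1), Takai iodo-olefination, Kumada coupling and Markovnikov hydration.

Key step: step 7

Remark: the carbinol carbon created in step 16 is carried as a mixture of epimers, because step 17 removes it.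

**Route**

Step 1
Reactants: 1 geraniol
Product: 2 (2S,3S)-2,3-epoxygeraniol
Conditions: Ti(OiPr)4 (5 mol %), L-(+)-diethyl tartrate (7 mol %), anhydrous t-BuOOH, 4 Å MS, CH2Cl2, −20 °C
Reagents that add atoms: tert-butyl hydroperoxide, CC(C)(C)OO
Why: The Sharpless asymmetric epoxidation is directed by the allylic hydroxyl, so only the 2,3-alkene reacts, and the L-(+)-tartrate ligand delivers oxygen to the face that gives the (2S,3S)-epoxide, from which all later chirality derives.

Step 2
Reactants: 2 (2S,3S)-2,3-epoxygeraniol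
Product: 3 (2S,3S)-2,3-epoxygeranyl tert-butyldimethylsilyl ether
Conditions: TBSCl, imidazole, CH2Cl2, 0 °C to rt
Reagents that add atoms: tert-butyldimethylsilyl chloride, CC(C)(C)[Si](C)(C)Cl
Why: Standard imidazole-mediated silylation of a primary alcohol installs the silyloxymethyl group that has to migrate in step 3 and leaves both epoxide stereocentres untouched.

Step 3
Reactants: 3 (2S,3S)-2,3-epoxygeranyl tert-butyldimethylsilyl ether
Product: 4 (S)-2-(tert-butyldimethylsilyloxymethyl)-2,6-dimethylhept-5-enal
Conditions: Me3Al (2 equiv) + 4-bromo-2,6-di-tert-butylphenol (4 equiv), CH2Cl2, rt, to give MeAl(OAr)2 (Ar = 4-bromo-2,6-di-tert-butylphenyl); then 3, −78 °C; aqueous work-up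
Reagents that add atoms: none
Why: In this organoaluminium-promoted epoxy silyl ether rearrangement (a semipinacol-type 1,2-shift) the bulky oxophilic Lewis acid opens the epoxide at the tertiary C3 and the silyloxymethyl group migrates from C2 to C3 anti to the departing oxygen, so the epoxide configuration is transferred with inversion into the (S)-configured quaternary carbon (future ring C1) while C2 becomes the aldehyde.

Step 4
Reactants: 4 (S)-2-(tert-butyldimethylsilyloxymethyl)-2,6-dimethylhept-5-enal
Product: 5 (1E,3R)-3-(tert-butyldimethylsilyloxymethyl)-1-iodo-3,7-dimethylocta-1,6-diene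
Conditions: CrCl2 (6 equiv), CHI3 (2 equiv), THF, 0 °C to rt
Reagents that add atoms: iodoform, IC(I)I
Why: The Takai olefination adds a geminal dichromium species to the aldehyde and is reliably E-selective for α-branched aldehydes, and its neutral conditions spare the silyl ether, the trisubstituted alkene and the non-enolisable quaternary centre.

Step 5
Reactants: 5 (1E,3R)-3-(tert-butyldimethylsilyloxymethyl)-1-iodo-3,7-dimethylocta-1,6-diene
Product: 6 (2E,4R)-4-(tert-butyldimethylsilyloxymethyl)-4,8-dimethyl-1-(trimethylsilyl)nona-2,7-diene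
Conditions: Me3SiCH2MgCl (1.5 equiv), Pd(PPh3)4 (5 mol %), THF, rt
Reagents that add atoms: (trimethylsilyl)methylmagnesium chloride, C[Si](C)(C)C[Mg]Cl
Why: Kumada–Corriu coupling of an alkenyl iodide with (trimethylsilyl)methylmagnesium chloride proceeds with retention of alkene geometry and so secures the (E)-allylsilane, which a non-stabilised and therefore Z-selective β-silylethylidene ylide would not.

Step 6
Reactants: 6 (2E,4R)-4-(tert-butyldimethylsilyloxymethyl)-4,8-dimethyl-1-(trimethylsilyl)nona-2,7-diene
Product: 7 (6R,7E)-6-(tert-butyldimethylsilyloxymethyl)-2,6-dimethyl-9-(trimethylsilyl)non-7-en-2-ol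
Conditions: Co(acac)2 (20 mol %), PhSiH3 (2.5 equiv), O2 (1 atm), THF, rt
Reagents that add atoms: dioxygen, O=O
Why: The Mukaiyama hydration works by hydrogen-atom transfer from a cobalt hydride and follows radical stability, so the trisubstituted alkene (tertiary site, hydrogen delivered to an unhindered CH) should react in Markovnikov fashion well before the neopentyl-shielded 1,2-disubstituted allylsilane alkene, and no stereocentre is formed.

Step 7
Reactants: 7 (6R,7E)-6-(tert-butyldimethylsilyloxymethyl)-2,6-dimethyl-9-(trimethylsilyl)non-7-en-2-ol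
Product: 10 (1R,2R)-1-(tert-butyldimethylsilyloxymethyl)-1,3,3-trimethyl-2-vinylcyclohexane, via tertiary carbocation 8 (not isolated), via beta-silyl carbocation 9 (not isolated)
Conditions: SnCl4 (1.1 equiv), CH2Cl2 (dilute), −78 °C
Reagents that add atoms: none
Why: Coordination of SnCl4 to the hydroxyl of 7 and heterolysis of the C–O bond give the tertiary carbocation 8 at the future C3; the allylsilane then bonds to it through its γ-carbon (future C2), which creates C2–C3 and the hyperconjugatively stabilised cation 9, and chloride strips the silyl group from 9 to release the vinyl group of 10. The closest known reaction type is the allylsilane-terminated cation–olefin cyclisation, an intramolecular Hosomi–Sakurai alkylation by a tertiary alkyl cation. Only one ring is made, the cyclohexane C1–C6, and its closure is 6-exo as judged from the reacting C=C bond (the β-carbon stays outside the ring), with a chair-shaped array of the six ring atoms. The new stereocentre C2 is governed by the quaternary C1: with the alkenyl unit equatorial, the chair that puts the small C1 methyl rather than CH2OTBS into the axial site, where it faces one methyl of the cationic C3 across the ring, should be lower in energy, and it places vinyl trans to CH2OTBS, that is (1R,2R). Regioselectivity for the hindered inner alkene carbon is secured by the β-silicon effect, and the E geometry keeps CH2SiMe3 clear of C1 so that the C–Si bond can align with the π system anti to the incoming cation. Chemoselectivity requires closure to outrun proton loss from 8 and protodesilylation, which the low temperature, the intramolecular six-membered geometry and the high nucleophilicity of the allylsilane favour, whereas facial discrimination has nothing to draw on but the steric gap between CH3 and CH2OTBS, so a minor C2 epimer may have to be removed by chromatography.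

Step 8
Reactants: 10 (1R,2R)-1-(tert-butyldimethylsilyloxymethyl)-1,3,3-trimethyl-2-vinylcyclohexane
Product: 12 (1R,2R)-2-(but-3-en-1-yl)-1-(tert-butyldimethylsilyloxymethyl)-1,3,3-trimethylcyclohexane, via B-alkyl-9-BBN adduct 11 (not isolated)
Conditions: 9-BBN (1.5 equiv), THF, 60 °C; then vinyl bromide (1 M in THF), PdCl2(dppf) (5 mol %), 3 M aq NaOH, 50 °C, sealed vessel
Reagents that add atoms: vinyl bromide, C=CBr
Why: Hydroboration with 9-BBN places boron on the unhindered terminal carbon and the B-alkyl Suzuki–Miyaura coupling with vinyl bromide then adds two carbons there, so the arm grows away from the congested C2, C2 never becomes α to a carbonyl group, and the terminal alkene serves as a latent methyl ketone that needs no protecting group.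

Step 9
Reactants: 12 (1R,2R)-2-(but-3-en-1-yl)-1-(tert-butyldimethylsilyloxymethyl)-1,3,3-trimethylcyclohexane
Product: 13 [(1R,2R)-2-(but-3-en-1-yl)-1,3,3-trimethylcyclohexyl]methanol
Conditions: Bu4NF (TBAF), THF, rt to 50 °C
Reagents that add atoms: none
Why: Fluoride-induced desilylation is driven by the strong Si–F bond and touches neither the terminal alkene nor the stereocentres, gentle warming compensating for the neopentyl position of the ether.

Step 10
Reactants: 13 [(1R,2R)-2-(but-3-en-1-yl)-1,3,3-trimethylcyclohexyl]methanol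
Product: 14 (1R,2R)-2-(but-3-en-1-yl)-1,3,3-trimethylcyclohexane-1-carbaldehyde
Conditions: Dess–Martin periodinane, CH2Cl2, 0 °C to rt
Reagents that add atoms: none
Why: Dess–Martin oxidation converts hindered primary alcohols into aldehydes under neutral conditions without over-oxidation, and the aldehyde has no α-hydrogen, so C1 cannot epimerise.

Step 11
Reactants: 15 but-3-yn-1-ol
Product: 16 tert-butyl(but-3-yn-1-yloxy)dimethylsilane
Conditions: TBSCl, imidazole, CH2Cl2, 0 °C to rt
Reagents that add atoms: tert-butyldimethylsilyl chloride, CC(C)(C)[Si](C)(C)Cl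
Why: Routine silylation masks the hydroxyl so that it neither consumes trimethylaluminium nor ends up undifferentiated from the allylic hydroxyl made in step 12.

Step 12
Reactants: 16 tert-butyl(but-3-yn-1-yloxy)dimethylsilane
Product: 19 (E)-5-(tert-butyldimethylsilyloxy)-3-methylpent-2-en-1-ol, via alkenyldimethylalane 17 (not isolated), via lithium alkenylalanate 18 (not isolated)
Conditions: Me3Al (2.5 equiv), Cp2ZrCl2 (25 mol %), CH2Cl2, 0 °C to rt; evaporate; n-BuLi, hexane–THF, −78 to 0 °C; (CH2O)n, rt; aqueous work-up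
Reagents that add atoms: trimethylaluminium, C[Al](C)C; paraformaldehyde (as formaldehyde), C=O
Why: The zirconium-catalysed Negishi carboalumination adds methyl and aluminium syn across the terminal alkyne with aluminium at the terminus, and hydroxymethylation of the derived alanate with formaldehyde occurs with retention, which fixes the E trisubstituted alkene of the target.

Step 13
Reactants: 19 (E)-5-(tert-butyldimethylsilyloxy)-3-methylpent-2-en-1-ol
Product: 20 (E)-5-(tert-butyldimethylsilyloxy)-1-(tert-butyldiphenylsilyloxy)-3-methylpent-2-ene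
Conditions: TBDPSCl, imidazole, CH2Cl2, rt
Reagents that add atoms: tert-butyldiphenylsilyl chloride, CC(C)(C)[Si](Cl)(c1ccccc1)c1ccccc1
Why: Silylation with the bulkier and more acid-stable tert-butyldiphenylsilyl group differentiates the two primary oxygens and gives an allylic ether that tolerates alkyllithium reagents, oxidants and the Wacker medium.

Step 14
Reactants: 20 (E)-5-(tert-butyldimethylsilyloxy)-1-(tert-butyldiphenylsilyloxy)-3-methylpent-2-ene
Product: 21 (E)-5-(tert-butyldiphenylsilyloxy)-3-methylpent-3-en-1-ol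
Conditions: camphorsulfonic acid (10 mol %), MeOH–CH2Cl2, 0 °C
Reagents that add atoms: none
Why: Acid-catalysed methanolysis cleaves a primary tert-butyldimethylsilyl ether far faster than a tert-butyldiphenylsilyl ether, so only the homoallylic hydroxyl is released.

Step 15
Reactants: 21 (E)-5-(tert-butyldiphenylsilyloxy)-3-methylpent-3-en-1-ol
Product: 22 (E)-tert-butyl[(5-iodo-3-methylpent-2-en-1-yl)oxy]diphenylsilane
Conditions: I2, PPh3, imidazole, CH2Cl2, 0 °C
Reagents that add atoms: iodine, II
Why: The Appel-type iodination replaces the primary hydroxyl by SN2 displacement of the oxyphosphonium ion under nearly neutral conditions that disturb neither the E alkene nor the allylic silyl ether.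

Step 16
Reactants: 14 (1R,2R)-2-(but-3-en-1-yl)-1,3,3-trimethylcyclohexane-1-carbaldehyde; 22 (E)-tert-butyl[(5-iodo-3-methylpent-2-en-1-yl)oxy]diphenylsilane
Product: 24 (E)-1-[(1R,2R)-2-(but-3-en-1-yl)-1,3,3-trimethylcyclohexyl]-6-(tert-butyldiphenylsilyloxy)-4-methylhex-4-en-1-ol (both carbinol epimers), via homoallyllithium 23 (not isolated)
Conditions: 22 (1.3 equiv), t-BuLi (2.6 equiv), Et2O–pentane, −78 °C; then 14, −78 °C to 0 °C; H2O quench
Reagents that add atoms: none
Why: Lithium–iodine exchange with two equivalents of t-BuLi is faster at −78 °C than any reaction of the allylic silyl ether, and the unhindered primary alkyllithium 23 adds 1,2 to the non-enolisable neopentyl aldehyde, the new carbinol centre being formed without control and without consequence because step 17 removes it.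

Step 17
Reactants: 24 (E)-1-[(1R,2R)-2-(but-3-en-1-yl)-1,3,3-trimethylcyclohexyl]-6-(tert-butyldiphenylsilyloxy)-4-methylhex-4-en-1-ol
Product: 25 (E)-1-[(1R,2R)-2-(but-3-en-1-yl)-1,3,3-trimethylcyclohexyl]-6-(tert-butyldiphenylsilyloxy)-4-methylhex-4-en-1-one
Conditions: Dess–Martin periodinane, CH2Cl2, rt
Reagents that add atoms: none
Why: Dess–Martin oxidation is effective for crowded secondary alcohols, converges both carbinol epimers on one ketone and leaves both alkenes and the silyl ether intact.

Step 18
Reactants: 25 (E)-1-[(1R,2R)-2-(but-3-en-1-yl)-1,3,3-trimethylcyclohexyl]-6-(tert-butyldiphenylsilyloxy)-4-methylhex-4-en-1-one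
Product: 26 (E)-6-(tert-butyldiphenylsilyloxy)-4-methyl-1-[(1R,2R)-1,3,3-trimethyl-2-(3-oxobutyl)cyclohexyl]hex-4-en-1-one
Conditions: PdCl2 (10 mol %), Cu(OAc)2 (20 mol %), O2 (1 atm), DMA–H2O 7:1, rt
Reagents that add atoms: water, O
Why: The Tsuji–Wacker oxidation hydroxypalladates only the monosubstituted alkene, with Markovnikov attack of water, so the butenyl arm becomes the 3-oxobutyl arm while the trisubstituted alkene, which binds divalent palladium poorly, is left alone.

Step 19
Reactants: 26 (E)-6-(tert-butyldiphenylsilyloxy)-4-methyl-1-[(1R,2R)-1,3,3-trimethyl-2-(3-oxobutyl)cyclohexyl]hex-4-en-1-one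
Product: 27 (E)-6-hydroxy-4-methyl-1-[(1R,2R)-1,3,3-trimethyl-2-(3-oxobutyl)cyclohexyl]hex-4-en-1-one
Conditions: HF·pyridine, pyridine, THF, 0 °C to rt
Reagents that add atoms: none
Why: Buffered fluoride cleaves the Si–O bond under weakly acidic conditions, which avoids base-induced aldol reaction between the two ketones as well as allylic ionisation.

Step 20
Reactants: 27 (E)-6-hydroxy-4-methyl-1-[(1R,2R)-1,3,3-trimethyl-2-(3-oxobutyl)cyclohexyl]hex-4-en-1-one
Product: 28 (E)-3-methyl-6-oxo-6-[(1R,2R)-1,3,3-trimethyl-2-(3-oxobutyl)cyclohexyl]hex-2-en-1-yl acetate (target, CNP0326957.1)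
Conditions: Ac2O, Et3N, DMAP (cat.), CH2Cl2, 0 °C
Reagents that add atoms: acetic anhydride, CC(=O)OC(C)=O
Why: DMAP-catalysed acetylation of the only hydroxyl group, a primary allylic one, completes the target without affecting C1, C2 or the E alkene.

**Compound list**

1 | geraniol, (E)-3,7-dimethylocta-2,6-dien-1-ol | CC(C)=CCC/C(C)=C/CO | starting material
2 | (2S,3S)-2,3-epoxygeraniol | CC(C)=CCC[C@]1(C)O[C@H]1CO | intermediate
3 | (2S,3S)-2,3-epoxygeranyl tert-butyldimethylsilyl ether | CC(C)=CCC[C@]1(C)O[C@H]1CO[Si](C)(C)C(C)(C)C | intermediate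
4 | (S)-2-(tert-butyldimethylsilyloxymethyl)-2,6-dimethylhept-5-enal | CC(C)=CCC[C@@](C=O)(C)CO[Si](C)(C)C(C)(C)C | intermediate
5 | (1E,3R)-3-(tert-butyldimethylsilyloxymethyl)-1-iodo-3,7-dimethylocta-1,6-diene | CC(C)=CCC[C@@](/C=C/I)(C)CO[Si](C)(C)C(C)(C)C | intermediate
6 | (2E,4R)-4-(tert-butyldimethylsilyloxymethyl)-4,8-dimethyl-1-(trimethylsilyl)nona-2,7-diene | CC(C)=CCC[C@@](/C=C/C[Si](C)(C)C)(C)CO[Si](C)(C)C(C)(C)C | intermediate
7 | (6R,7E)-6-(tert-butyldimethylsilyloxymethyl)-2,6-dimethyl-9-(trimethylsilyl)non-7-en-2-ol (key-step precursor) | CC(C)(O)CCC[C@@](/C=C/C[Si](C)(C)C)(C)CO[Si](C)(C)C(C)(C)C | intermediate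
8 | tertiary carbocation from 7 (charge at future C3), not isolated | C[C+](C)CCC[C@@](/C=C/C[Si](C)(C)C)(C)CO[Si](C)(C)C(C)(C)C | intermediate
9 | ring-closed beta-silyl carbocation, not isolated | C[Si](C)(C)C[CH+][C@@H]1C(C)(C)CCC[C@@]1(C)CO[Si](C)(C)C(C)(C)C | intermediate
10 | (1R,2R)-1-(tert-butyldimethylsilyloxymethyl)-1,3,3-trimethyl-2-vinylcyclohexane, vinyl trans to silyloxymethyl (key-step product) | C=C[C@@H]1C(C)(C)CCC[C@@]1(C)CO[Si](C)(C)C(C)(C)C | intermediate
11 | B-alkyl-9-BBN adduct of 10, not isolated | B1(C2CCCC1CCC2)CC[C@@H]3C(C)(C)CCC[C@@]3(C)CO[Si](C)(C)C(C)(C)C | intermediate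
12 | (1R,2R)-2-(but-3-en-1-yl)-1-(tert-butyldimethylsilyloxymethyl)-1,3,3-trimethylcyclohexane | C=CCC[C@@H]1C(C)(C)CCC[C@@]1(C)CO[Si](C)(C)C(C)(C)C | intermediate
13 | [(1R,2R)-2-(but-3-en-1-yl)-1,3,3-trimethylcyclohexyl]methanol | C=CCC[C@@H]1C(C)(C)CCC[C@@]1(C)CO | intermediate
14 | (1R,2R)-2-(but-3-en-1-yl)-1,3,3-trimethylcyclohexane-1-carbaldehyde | C=CCC[C@@H]1C(C)(C)CCC[C@@]1(C)C=O | intermediate
15 | but-3-yn-1-ol | C#CCCO | starting material
16 | tert-butyl(but-3-yn-1-yloxy)dimethylsilane | C#CCCO[Si](C)(C)C(C)(C)C | intermediate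
17 | (E)-alkenyldimethylalane from 16, not isolated | CC(C)(C)[Si](C)(C)OCC/C(C)=C/[Al](C)C | intermediate
18 | lithium butyl(alkenyl)dimethylalanate, not isolated | [Li+].CC(C)(C)[Si](C)(C)OCC/C(C)=C/[Al-](C)(C)CCCC | intermediate
19 | (E)-5-(tert-butyldimethylsilyloxy)-3-methylpent-2-en-1-ol | CC(C)(C)[Si](C)(C)OCC/C(C)=C/CO | intermediate
20 | (E)-5-(tert-butyldimethylsilyloxy)-1-(tert-butyldiphenylsilyloxy)-3-methylpent-2-ene | CC(C)(C)[Si](C)(C)OCC/C(C)=C/CO[Si](c1ccccc1)(c1ccccc1)C(C)(C)C | intermediate
21 | (E)-5-(tert-butyldiphenylsilyloxy)-3-methylpent-3-en-1-ol | OCC/C(C)=C/CO[Si](c1ccccc1)(c1ccccc1)C(C)(C)C | intermediate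
22 | (E)-tert-butyl[(5-iodo-3-methylpent-2-en-1-yl)oxy]diphenylsilane | ICC/C(C)=C/CO[Si](c1ccccc1)(c1ccccc1)C(C)(C)C | intermediate
23 | (E)-5-(tert-butyldiphenylsilyloxy)-3-methylpent-3-en-1-yllithium, not isolated | [Li]CC/C(C)=C/CO[Si](c1ccccc1)(c1ccccc1)C(C)(C)C | intermediate
24 | (E)-1-[(1R,2R)-2-(but-3-en-1-yl)-1,3,3-trimethylcyclohexyl]-6-(tert-butyldiphenylsilyloxy)-4-methylhex-4-en-1-ol, both carbinol epimers | C=CCC[C@@H]1C(C)(C)CCC[C@@]1(C)C(O)CC/C(C)=C/CO[Si](c1ccccc1)(c1ccccc1)C(C)(C)C | intermediate
25 | (E)-1-[(1R,2R)-2-(but-3-en-1-yl)-1,3,3-trimethylcyclohexyl]-6-(tert-butyldiphenylsilyloxy)-4-methylhex-4-en-1-one | C=CCC[C@@H]1C(C)(C)CCC[C@@]1(C)C(=O)CC/C(C)=C/CO[Si](c1ccccc1)(c1ccccc1)C(C)(C)C | intermediate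
26 | (E)-6-(tert-butyldiphenylsilyloxy)-4-methyl-1-[(1R,2R)-1,3,3-trimethyl-2-(3-oxobutyl)cyclohexyl]hex-4-en-1-one | CC(=O)CC[C@@H]1C(C)(C)CCC[C@@]1(C)C(=O)CC/C(C)=C/CO[Si](c1ccccc1)(c1ccccc1)C(C)(C)C | intermediate
27 | (E)-6-hydroxy-4-methyl-1-[(1R,2R)-1,3,3-trimethyl-2-(3-oxobutyl)cyclohexyl]hex-4-en-1-one | CC(=O)CC[C@@H]1C(C)(C)CCC[C@@]1(C)C(=O)CC/C(C)=C/CO | intermediate
28 | (E)-3-methyl-6-oxo-6-[(1R,2R)-1,3,3-trimethyl-2-(3-oxobutyl)cyclohexyl]hex-2-en-1-yl acetate | CC(=O)CC[C@@H]1C(C)(C)CCC[C@@]1(C)C(=O)CC/C(C)=C/COC(C)=O | target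

**Step count and risks**

Total step count: 20.
Longest linear sequence: 15 steps (steps 1–10 and 16–20, from geraniol). The side branch (steps 11–15) joins at step 16.

Steps most likely to fail:

1. Step 7. Proton loss from the tertiary cation and acid-induced loss of the allylic silyl group may outrun bond formation at the crowded inner alkene carbon, and facial discrimination by C1 may be weak.
   - The fallback sets out from aldehyde 4 and comes back at 12. It makes the same C2–C3 bond by a radical instead of a cation.
   - Horner–Wadsworth–Emmons reaction of 4 with trimethyl phosphonoacetate (NaH, THF) should give the methyl (E)-enoate F1.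
   - Hydrogen-atom transfer from an iron hydride (Fe(acac)3, PhSiH3, EtOH, 60 °C) to the trisubstituted alkene generates a tertiary radical at C3. This radical closes 6-exo onto the enoate β-carbon (a reductive Giese-type cyclisation) to give the cyclohexylacetic ester F2.
   - LiAlH4 (Et2O, 0 °C) reduces it to the primary alcohol F3, at which stage C2 epimers can be separated.
   - I2, PPh3 and imidazole convert this into the primary iodide F4, and copper-catalysed coupling with CH2=CHMgBr (CuI, THF, −20 °C) gives 12.

2. Step 6. Hydrogen-atom transfer to, or oxidation of, the allylsilane alkene may compete with hydration of the trisubstituted alkene.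
   - The fallback sets out from iodoalkene 5 and comes back at 7. It makes the allylsilane last, so that it never meets an oxidant.
   - mCPBA (NaHCO3, CH2Cl2, 0 °C) attacks only the electron-rich trisubstituted alkene, the iodoalkene being deactivated, and gives the epoxy iodoalkene F5 (epimers at the epoxide CH, of no consequence).
   - LiEt3BH (THF, 0 °C) opens the epoxide at its less substituted carbon to give the tertiary alcohol iodoalkene F6.
   - Kumada coupling with excess Me3SiCH2MgCl and Pd(PPh3)4, the first equivalent being spent on the hydroxyl, gives 7.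

3. Step 16. The homoallyllithium may decay by intramolecular displacement of the allylic silyloxide or by proton abstraction. Its addition to the hindered neopentyl aldehyde may also be slow enough for hydride transfer to compete.
   - The fallback sets out from aldehyde 14 and comes back at ketone 25. It moves the fragment union to an enolate alkylation.
   - MeMgBr (THF, 0 °C) gives the methyl carbinol F7, and Dess–Martin oxidation gives the methyl ketone F8, which can enolise only toward its methyl group.
   - LiN(iPr)2 (THF, −78 °C) gives the lithium enolate F9.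
   - The electrophile is made from prenol. TBDPSCl and imidazole give the prenyl silyl ether F10. E-selective allylic oxidation (SeO2 cat., t-BuOOH, CH2Cl2) gives the (E)-allylic alcohol F11, and CBr4 with PPh3 gives the (E)-allylic bromide F12.
   - Alkylation of F9 with F12 (THF–DMPU, −78 to −20 °C) gives 25.

**Further compounds**

F1 | step 7 | methyl (2E,4R)-4-(tert-butyldimethylsilyloxymethyl)-4,8-dimethylnona-2,7-dienoate | CC(C)=CCC[C@@](/C=C/C(=O)OC)(C)CO[Si](C)(C)C(C)(C)C
F2 | step 7 | methyl 2-[(1R,2R)-2-(tert-butyldimethylsilyloxymethyl)-2,6,6-trimethylcyclohexyl]acetate | COC(=O)C[C@@H]1C(C)(C)CCC[C@@]1(C)CO[Si](C)(C)C(C)(C)C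
F3 | step 7 | 2-[(1R,2R)-2-(tert-butyldimethylsilyloxymethyl)-2,6,6-trimethylcyclohexyl]ethan-1-ol | OCC[C@@H]1C(C)(C)CCC[C@@]1(C)CO[Si](C)(C)C(C)(C)C
F4 | step 7 | (1R,2R)-1-(tert-butyldimethylsilyloxymethyl)-2-(2-iodoethyl)-1,3,3-trimethylcyclohexane | ICC[C@@H]1C(C)(C)CCC[C@@]1(C)CO[Si](C)(C)C(C)(C)C
F5 | step 6 | (1E,3R)-3-(tert-butyldimethylsilyloxymethyl)-6,7-epoxy-1-iodo-3,7-dimethyloct-1-ene, both C6 epimers | CC1(C)OC1CC[C@@](/C=C/I)(C)CO[Si](C)(C)C(C)(C)C
F6 | step 6 | (6R,7E)-6-(tert-butyldimethylsilyloxymethyl)-8-iodo-2,6-dimethyloct-7-en-2-ol | CC(C)(O)CCC[C@@](/C=C/I)(C)CO[Si](C)(C)C(C)(C)C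
F7 | step 16 | 1-[(1R,2R)-2-(but-3-en-1-yl)-1,3,3-trimethylcyclohexyl]ethan-1-ol, both carbinol epimers | C=CCC[C@@H]1C(C)(C)CCC[C@@]1(C)C(C)O
F8 | step 16 | 1-[(1R,2R)-2-(but-3-en-1-yl)-1,3,3-trimethylcyclohexyl]ethan-1-one | C=CCC[C@@H]1C(C)(C)CCC[C@@]1(C)C(C)=O
F9 | step 16 | lithium enolate of F8 | C=CCC[C@@H]1C(C)(C)CCC[C@@]1(C)C(=C)O[Li]
F10 | step 16 | tert-butyl[(3-methylbut-2-en-1-yl)oxy]diphenylsilane | CC(C)=CCO[Si](c1ccccc1)(c1ccccc1)C(C)(C)C
F11 | step 16 | (E)-4-(tert-butyldiphenylsilyloxy)-2-methylbut-2-en-1-ol | OC/C(C)=C/CO[Si](c1ccccc1)(c1ccccc1)C(C)(C)C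
F12 | step 16 | (E)-[(4-bromo-3-methylbut-2-en-1-yl)oxy](tert-butyl)diphenylsilane | BrC/C(C)=C/CO[Si](c1ccccc1)(c1ccccc1)C(C)(C)C
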